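**Plan**

- Retrosynthesis: with the two ring B acetals removed last, ring A is cut at C7–C8 and C5–C6. This returns a 6-aryl-4-pyranone-3-carboxylate (ring C carrying ring B) and an acetyl unit.
- The pyranone is cut at O1–C2 and C4–C4a into γ-prenylated methyl acetoacetate and an arylpropioloyl chloride. The latter goes back through the alkyne to 2,4-dihydroxybenzaldehyde.
- Forward: ring B is bought; ring C closes by C-acylation and 6-endo-dig oxa-Michael addition; ring A is built last on ring C by lateral acetylation and Claisen closure; deprotection follows.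
- Enabling feature: ring A is a phloroglucinol in which C5–O is an ester carbonyl, C7–O an acetyl carbonyl and C8 the ring-attached CH2 of the 2-alkyl chain of the pyranone. That CH2 already bears the CH2CH=CMe2 residue that ends as the 8-prenyl group.
- Stereochemistry: the target has no stereocentre and no stereogenic double bond, so nothing needs to be controlled.

Key step: step 7

Remark on the chemistry: the only sp3 stereocentre on the way (in intermediate 12) forms racemic and is erased on aromatisation. 1-Acetylbenzotriazole is taken as the acetyl donor because it is not a Claisen-prone ester and its leaving group departs in the flask, which frees the ketone for the ring closure.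

**Step 1**
Reactants: 1 2,4-dihydroxybenzaldehyde
Product: 2 2,4-bis(methoxymethoxy)benzaldehyde
Conditions: NaH (2.4 equiv), DMF, 0 °C; MOMCl (2.4 equiv), 0 °C to rt
Reagents that add atoms: chloromethyl methyl ether (MOMCl), COCCl
Why: Williamson-type O-alkylation of both sodium phenoxides (NaH also opens the chelated ortho hydroxyl) should give acetal ethers that tolerate organolithium and amide bases and fall to mild acid at the end.

**Step 2**
Reactants: 2 2,4-bis(methoxymethoxy)benzaldehyde
Product: 3 1-ethynyl-2,4-bis(methoxymethoxy)benzene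
Conditions: dimethyl (1-diazo-2-oxopropyl)phosphonate, K2CO3, MeOH, rt
Reagents that add atoms: dimethyl (1-diazo-2-oxopropyl)phosphonate (Ohira–Bestmann reagent), CC(=O)C(=[N+]=[N-])P(=O)(OC)OC
Why: The Ohira–Bestmann variant of the Seyferth–Gilbert homologation converts a non-enolisable aryl aldehyde into the terminal alkyne under mildly basic conditions that leave the acetals untouched.

**Step 3**
Reactants: 3 1-ethynyl-2,4-bis(methoxymethoxy)benzene
Product: 4 3-[2,4-bis(methoxymethoxy)phenyl]prop-2-ynoic acid
Conditions: n-BuLi (1.0 equiv), THF, −78 °C; CO2 (g), −78 to 0 °C; cold dilute HCl to pH 3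
Reagents that add atoms: carbon dioxide, O=C=O
Why: One equivalent of n-BuLi should remove the acidic alkyne proton at −78 °C much faster than it metalates the ring next to the acetals, and carboxylation of the lithium acetylide is a standard route to arylpropiolic acids.

**Step 4**
Reactants: 4 3-[2,4-bis(methoxymethoxy)phenyl]prop-2-ynoic acid
Product: 5 3-[2,4-bis(methoxymethoxy)phenyl]prop-2-ynoyl chloride
Conditions: 1-chloro-N,N,2-trimethylprop-1-en-1-amine, CH2Cl2, 0 °C to rt; used crude
Reagents that add atoms: 1-chloro-N,N,2-trimethylprop-1-en-1-amine (Ghosez reagent), CC(C)=C(Cl)N(C)C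
Why: The Ghosez chloroenamine forms the acid chloride under neutral conditions, so no HCl is released that could cleave the acetals or add to the triple bond.

**Step 5**
Reactants: 6 methyl acetoacetate; 7 prenyl bromide (1-bromo-3-methylbut-2-ene)
Product: 8 methyl 7-methyl-3-oxooct-6-enoate
Conditions: NaH, THF, 0 °C; n-BuLi, 0 °C; 7, 0 °C to rt; dilute HCl
Reagents that add atoms: none
Why: In the Weiler dianion alkylation the more basic terminal carbanion of the acetoacetate dianion is alkylated selectively by the allylic bromide in an SN2 reaction.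

**Step 6**
Reactants: 5 3-[2,4-bis(methoxymethoxy)phenyl]prop-2-ynoyl chloride; 8 methyl 7-methyl-3-oxooct-6-enoate
Product: 10 methyl 6-[2,4-bis(methoxymethoxy)phenyl]-2-(4-methylpent-3-en-1-yl)-4-oxo-4H-pyran-3-carboxylate, via triacylmethane ynone 9 (not isolated)
Conditions: MgCl2, pyridine, CH2Cl2, 0 °C to rt; then K2CO3, acetone, rt
Reagents that add atoms: none
Why: The magnesium chelate of the β-keto ester is acylated on carbon by the acid chloride (Rathke-type soft-enolisation C-acylation), and the ketone enol oxygen of 9 then adds to the aryl-bearing alkyne carbon in a 6-endo-dig oxa-Michael closure, the classical pyranone synthesis from β-keto esters and arylpropioloyl chlorides.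

**Step 7**
Reactants: 10 methyl 6-[2,4-bis(methoxymethoxy)phenyl]-2-(4-methylpent-3-en-1-yl)-4-oxo-4H-pyran-3-carboxylate; 11 1-acetyl-1H-benzotriazole
Product: 13 2-[2,4-bis(methoxymethoxy)phenyl]-5,7-dihydroxy-8-(3-methylbut-2-en-1-yl)-4H-chromen-4-one, via C-acetylated pyranone 12 (not isolated)
Conditions: LiN(iPr)2 (1.1 equiv), THF, −78 °C; 11 (1.1 equiv), −78 °C; then LiN(iPr)2 (2.5 equiv), −78 °C to rt; aq. NH4Cl
Reagents that add atoms: none
Why: Proposed new method: LiN(iPr)2 removes a proton from the ring-attached CH2 of the 2-alkyl chain, which is vinylogous to both the C4 carbonyl and the 3-ester, and the extended enolate is acetylated on that carbon by 11 (new C7–C8 bond) to give 12. The second charge of base removes first the remaining C8–H and then an acetyl CH3 proton, the terminal enolate carbon adds to the neighbouring ester carbonyl (new C5–C6 bond), methoxide leaves and the cyclohexenedione enolises twice to the aromatic 5,7-diol. The closest known reaction type is lateral acylation of ortho-toluate or 2-methyl-4-pyranone anions followed by Claisen closure to 1,3-dihydroxynaphthalenes, the biomimetic polyketide benzannulation; the new element is running both events in one flask on a 4-pyranone-3-carboxylate. Ring A closes in a 6-exo-trig mode (Dieckmann-type attack of an enolate on an exocyclic ester carbonyl through an all-sp2 tether), and no stereocentre results because the sp3 centre of 12 is planarised on aromatisation. The step needs C- rather than O-acetylation, metalation of the lateral CH2 rather than of C5–H, and closure on the ester rather than on C4; these are served in turn by the soft delocalised carbanion paired with an N-acylbenzotriazole donor, by the doubly vinylogous activation of the CH2, and by geometry, since attack at C4 would have to form a bridged ring with bridgehead double bonds. The position of the prenyl group is settled beforehand, as the carbon that is acetylated already carries the CH2CH=CMe2 residue and has no option but to end as C8.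

**Step 8**
Reactants: 13 2-[2,4-bis(methoxymethoxy)phenyl]-5,7-dihydroxy-8-(3-methylbut-2-en-1-yl)-4H-chromen-4-one
Product: 14 2-(2,4-dihydroxyphenyl)-5,7-dihydroxy-8-(3-methylbut-2-en-1-yl)-4H-chromen-4-one
Conditions: 3 M aq. HCl, MeOH, 40 °C
Reagents that add atoms: none
Why: Acid-catalysed acetal exchange with methanol removes aryl methoxymethyl ethers, a standard final deprotection for prenylated flavonoids, and the mild temperature should keep the prenyl double bond from adding the 7-hydroxyl.

**Compound list**

1 | 2,4-dihydroxybenzaldehyde | O=Cc1ccc(O)cc1O | starting material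
2 | 2,4-bis(methoxymethoxy)benzaldehyde | O=Cc1ccc(OCOC)cc1OCOC | intermediate
3 | 1-ethynyl-2,4-bis(methoxymethoxy)benzene | C#Cc1ccc(OCOC)cc1OCOC | intermediate
4 | 3-[2,4-bis(methoxymethoxy)phenyl]prop-2-ynoic acid | OC(=O)C#Cc1ccc(OCOC)cc1OCOC | intermediate
5 | 3-[2,4-bis(methoxymethoxy)phenyl]prop-2-ynoyl chloride | ClC(=O)C#Cc1ccc(OCOC)cc1OCOC | intermediate
6 | methyl acetoacetate | COC(=O)CC(C)=O | starting material
7 | prenyl bromide (1-bromo-3-methylbut-2-ene) | CC(C)=CCBr | starting material
8 | methyl 7-methyl-3-oxooct-6-enoate | COC(=O)CC(=O)CCC=C(C)C | intermediate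
9 | methyl 2-{3-[2,4-bis(methoxymethoxy)phenyl]prop-2-ynoyl}-7-methyl-3-oxooct-6-enoate (drawn as the triketo tautomer, present as enol or magnesium chelate) | COC(=O)C(C(=O)C#Cc1ccc(OCOC)cc1OCOC)C(=O)CCC=C(C)C | intermediate
10 | methyl 6-[2,4-bis(methoxymethoxy)phenyl]-2-(4-methylpent-3-en-1-yl)-4-oxo-4H-pyran-3-carboxylate | COC(=O)c1c(CCC=C(C)C)oc(-c2ccc(OCOC)cc2OCOC)cc1=O | intermediate
11 | 1-acetyl-1H-benzotriazole | CC(=O)n1nnc2ccccc12 | starting material
12 | methyl 6-[2,4-bis(methoxymethoxy)phenyl]-2-(6-methyl-2-oxohept-5-en-3-yl)-4-oxo-4H-pyran-3-carboxylate (racemic, present as its lithium enolate) | COC(=O)c1c(C(CC=C(C)C)C(C)=O)oc(-c2ccc(OCOC)cc2OCOC)cc1=O | intermediate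
13 | 2-[2,4-bis(methoxymethoxy)phenyl]-5,7-dihydroxy-8-(3-methylbut-2-en-1-yl)-4H-chromen-4-one | CC(C)=CCc1c(O)cc(O)c2c(=O)cc(-c3ccc(OCOC)cc3OCOC)oc12 | intermediate
14 | 2-(2,4-dihydroxyphenyl)-5,7-dihydroxy-8-(3-methylbut-2-en-1-yl)-4H-chromen-4-one | CC(C)=CCc1c(O)cc(O)c2c(=O)cc(-c3ccc(O)cc3O)oc12 | target

**Count**

Total steps: 8. Longest linear sequence: 7 steps (steps 1, 2, 3, 4, 6, 7, 8); step 5 is the side branch.

**Steps most likely to fail**

Step 7. The lateral enolate may be acetylated on oxygen, or be protonated by the more acidic acetylated product before acylation is complete. The ester, deactivated by conjugation with the C8 carbanion, may also resist the Claisen closure. The fallback gives up the pyranone route to ring A and uses the classical chalcone construction of ring C; it sets out from aldehyde 2 and returns at target 14. Commercial 2,4,6-trihydroxyacetophenone would be C-prenylated with 7 (aq. KOH, 0 °C) to 1-[2,4,6-trihydroxy-3-(3-methylbut-2-en-1-yl)phenyl]ethanone F1. MOMCl and iPr2NEt should etherify the 4-hydroxyl and the less hindered of the two chelated hydroxyls, giving 1-[2-hydroxy-4,6-bis(methoxymethoxy)-3-(3-methylbut-2-en-1-yl)phenyl]ethanone F2, whose free hydroxyl lies next to the prenyl group. Claisen–Schmidt condensation with 2 (KOH, EtOH) would give (E)-3-[2,4-bis(methoxymethoxy)phenyl]-1-[2-hydroxy-4,6-bis(methoxymethoxy)-3-(3-methylbut-2-en-1-yl)phenyl]prop-2-en-1-one F3. Oxidative cyclisation (catalytic I2, DMSO, 120 °C) would give 5,7-bis(methoxymethoxy)-2-[2,4-bis(methoxymethoxy)phenyl]-8-(3-methylbut-2-en-1-yl)-4H-chromen-4-one F4, and the conditions of step 8 would then remove all four acetals to reach 14.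

Step 6. Chloride or pyridine may add in conjugate fashion to the alkynoyl chloride, the enolate may be acylated on oxygen, or the enol may close 5-exo instead of 6-endo. The fallback reverses the roles of the two acyl partners so that no arylpropioloyl chloride is needed; it sets out from acid 4 and returns at pyranone 10. Acid 4 would be activated with 1,1'-carbonyldiimidazole to 1-{3-[2,4-bis(methoxymethoxy)phenyl]prop-2-ynoyl}-1H-imidazole F5. Chain extension with KO2CCH2CO2Me and MgCl2 (Masamune–Brooks) would give methyl 5-[2,4-bis(methoxymethoxy)phenyl]-3-oxopent-4-ynoate F6. C-acylation of its magnesium enolate (MgCl2, pyridine) with 5-methylhex-4-enoyl chloride F7, made from commercial 5-methylhex-4-enoic acid and (COCl)2, would give the same triacylmethane 9, which closes to 10 as in step 6.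

Step 8. Acid may promote addition of the 7-hydroxyl to the prenyl double bond (chroman formation) while the acetals are being cleaved. The fallback moves the acid treatment to a stage where no phenol flanks the alkene and finishes with fluoride; it sets out from pyranone 10 and returns at target 14. Acidic methanolysis of 10 would give methyl 6-(2,4-dihydroxyphenyl)-2-(4-methylpent-3-en-1-yl)-4-oxo-4H-pyran-3-carboxylate F8. TBSCl and imidazole would give methyl 6-[2,4-bis(tert-butyldimethylsilyloxy)phenyl]-2-(4-methylpent-3-en-1-yl)-4-oxo-4H-pyran-3-carboxylate F9. The conditions of step 7 with 11 would lead through methyl 6-[2,4-bis(tert-butyldimethylsilyloxy)phenyl]-2-(6-methyl-2-oxohept-5-en-3-yl)-4-oxo-4H-pyran-3-carboxylate F10 to 2-[2,4-bis(tert-butyldimethylsilyloxy)phenyl]-5,7-dihydroxy-8-(3-methylbut-2-en-1-yl)-4H-chromen-4-one F11. Bu4NF buffered with AcOH (THF, 0 °C) would then free 14; silyl loss already in the basic step would be harmless, since it leads to the same product.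

**Further compounds**

F1 | step 7 | 1-[2,4,6-trihydroxy-3-(3-methylbut-2-en-1-yl)phenyl]ethanone | CC(=O)c1c(O)cc(O)c(CC=C(C)C)c1O
F2 | step 7 | 1-[2-hydroxy-4,6-bis(methoxymethoxy)-3-(3-methylbut-2-en-1-yl)phenyl]ethanone | CC(=O)c1c(O)c(CC=C(C)C)c(OCOC)cc1OCOC
F3 | step 7 | (E)-3-[2,4-bis(methoxymethoxy)phenyl]-1-[2-hydroxy-4,6-bis(methoxymethoxy)-3-(3-methylbut-2-en-1-yl)phenyl]prop-2-en-1-one | COCOc1ccc(/C=C/C(=O)c2c(O)c(CC=C(C)C)c(OCOC)cc2OCOC)c(OCOC)c1
F4 | step 7 | 5,7-bis(methoxymethoxy)-2-[2,4-bis(methoxymethoxy)phenyl]-8-(3-methylbut-2-en-1-yl)-4H-chromen-4-one | CC(C)=CCc1c(OCOC)cc(OCOC)c2c(=O)cc(-c3ccc(OCOC)cc3OCOC)oc12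
F5 | step 6 | 1-{3-[2,4-bis(methoxymethoxy)phenyl]prop-2-ynoyl}-1H-imidazole | O=C(C#Cc1ccc(OCOC)cc1OCOC)n1ccnc1
F6 | step 6 | methyl 5-[2,4-bis(methoxymethoxy)phenyl]-3-oxopent-4-ynoate | COC(=O)CC(=O)C#Cc1ccc(OCOC)cc1OCOC
F7 | step 6 | 5-methylhex-4-enoyl chloride | CC(C)=CCCC(=O)Cl
F8 | step 8 | methyl 6-(2,4-dihydroxyphenyl)-2-(4-methylpent-3-en-1-yl)-4-oxo-4H-pyran-3-carboxylate | COC(=O)c1c(CCC=C(C)C)oc(-c2ccc(O)cc2O)cc1=O
F9 | step 8 | methyl 6-[2,4-bis(tert-butyldimethylsilyloxy)phenyl]-2-(4-methylpent-3-en-1-yl)-4-oxo-4H-pyran-3-carboxylate | COC(=O)c1c(CCC=C(C)C)oc(-c2ccc(O[Si](C)(C)C(C)(C)C)cc2O[Si](C)(C)C(C)(C)C)cc1=O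
F10 | step 8 | methyl 6-[2,4-bis(tert-butyldimethylsilyloxy)phenyl]-2-(6-methyl-2-oxohept-5-en-3-yl)-4-oxo-4H-pyran-3-carboxylate | COC(=O)c1c(C(CC=C(C)C)C(C)=O)oc(-c2ccc(O[Si](C)(C)C(C)(C)C)cc2O[Si](C)(C)C(C)(C)C)cc1=O
F11 | step 8 | 2-[2,4-bis(tert-butyldimethylsilyloxy)phenyl]-5,7-dihydroxy-8-(3-methylbut-2-en-1-yl)-4H-chromen-4-one | CC(C)=CCc1c(O)cc(O)c2c(=O)cc(-c3ccc(O[Si](C)(C)C(C)(C)C)cc3O[Si](C)(C)C(C)(C)C)oc12
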